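The readings come from a simulation from invented constants; scatter was added.

A small charge of catalyst works slowly: the teal run takes 12.0 h to bring target to 21.5%, and the ochre run reaches 21.6% at 0.833 h.

the same everywhere: substrate 0.10 M

| flask | catalyst | remark | time |
|---|---|---|---|
| teal | 0.027 mM | run made earlier |  |
| ochre | 0.36 mM | run made earlier |  |
| Wednesday's | 0.050 mM |  | 12 h |
| Saturday's | 0.10 mM |  | 12 h |
| Sunday's | 0.20 mM |  | 12 h |
| Tuesday's | 0.40 mM |  | 12 h |

| run | time / h | target / % | substrate / % |
|---|---|---|---|
| teal | 0.833 | 4.9 | 95.1 |
| teal | 2.50 | 10.6 | 90.4 |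
| teal | 4.00 | 13.9 | 85.5 |
| teal | 6.00 | 17.9 | 80.1 |
| teal | 10.0 | 21.4 | 74.6 |
| teal | 12.0 | 21.5 | 72.5 |
| ochre | 0.833 | 21.6 | 71.5 |
| ochre | 2.50 | 20.0 | 57.2 |
| ochre | 4.00 | 16.3 | 48.0 |
| ochre | 6.00 | 14.6 | 38.8 |
| ochre | 10.0 | 8.1 | 24.7 |
| ochre | 12.0 | 6.4 | 19.4 |

(standard deviation of a reading: 0.5 percentage points)

* amount of target at the end, in percent of the substrate charged for Wednesday's, Saturday's, Sunday's, Tuesday's, in this order
* the course of these numbers from the first flask to the last (hardly changes / falls, then rises / falls all the way / rises all the way / rises, then falls)

- reactions considered so far: catalyst <-> dormant form; catalyst + target -> catalyst + over-reaction product; substrate + catalyst <-> catalyst + target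
- "hardly changes" means that all values lie within two and a half points (for a concentration: within two and a half percent of the largest)

The flasks share c_substrate and time, and each holds twice the c_catalyst of the one before. So the question is what doubling c_catalyst does. Both steps that move substrate and target have catalyst as a partner, so with c_catalyst steady each is pseudo-first-order, with a rate constant proportional to c_catalyst. The exchange with the dormant form is first order both ways, so once relaxed it holds back the same share of a large charge as of a small one.

For Wednesday's, 0.600 mM·h is the dose, charged c_catalyst times elapsed time. Target should follow the dose. The readings test this: teal at 0.324 mM·h and ochre at 0.300 mM·h give 21.5% and 21.6%, with a scatter of 0.5 percentage points.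

So ochre's readings can stand in for the new flasks, with no fit. In this reckoning, Wednesday's 0.600 mM·h lies between the ochre doses where target reads 21.6% and 20.0%, and Saturday's 1.20 mM·h between those where it reads 20.0% and 16.3%. Sunday's 2.40 mM·h lies between the ochre doses where target reads 14.6% and 8.1%. Tuesday's 4.80 mM·h is larger than ochre's last dose, 4.32 mM·h, where target reads 6.4%. Ochre's target falls from its first reading on, so the row should fall.

The forecast works on the same scale, noting that “the target/substrate curves nearly superimpose on that scale”. From its estimated curve it gives 21.6%, 18.3%, 12.8% and 5.7%: falls all the way. Its first value sits at the top of the span read from ochre, and its last below ochre's last reading.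

    catalyst ⇌ dormant form (K = 0.410, k = 0.0130 min⁻¹)
    catalyst + target → catalyst + over-reaction product (k = 29.0 M⁻¹ min⁻¹)
    substrate + catalyst ⇌ catalyst + target (K = 0.420, k = 43.0 M⁻¹ min⁻¹)

The flasks give 21.9%, 18.3%, 12.5% and 5.75%: falls all the way. In Wednesday's, with each step taken net, target is made 4.03 times as fast as it is used up at 2.75 h, and that ratio is 0.833 at 12.0 h. Saturday's at 6.00 h has had 0.600 mM·h, the dose of Wednesday's end, and holds target 21.8% against Wednesday's 21.9%. Tuesday's at 6.00 h has had 2.40 mM·h, the dose of Sunday's end, and holds target 12.3% against Sunday's 12.5%.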